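**Retrosynthetic overview**
1. The target is (2S,4R)-4',7-dihydroxyflavan joined from its C4 to C6 of (−)-epiafzelechin. The interflavan C4–C6 bond is cut last (Friedel–Crafts coupling of a flavan-4-ol with a C8-brominated, benzylated epiafzelechin), before one global hydrogenolysis.
2. Ring C of the lower unit is cut at C4–C3 and at O1–C8a. A 2-bromobenzyl bromide (ring A with C4) and an α-alkoxy aryl ketone (C3, C2, O1, ring B) are joined in one domino C-benzylation/O-arylation to a 3-alkoxy-4H-chromene.
3. Enabling feature: in ring C of the lower unit the benzylic CH2 (C4) and the ether oxygen O1 sit on neighbouring carbons C4a and C8a of ring A, and C3 and C2 both carry oxygen. C4/C8a therefore map onto a bromomethyl/bromo pair, and C3–C2–O1 onto the α-carbon, carbonyl carbon and enolate oxygen of a glycolyl aryl ketone.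
4. Both stereocentres of the lower unit (C2, C3) are then set together by dynamic kinetic resolution in the transfer hydrogenation of the derived flavan-3-one.
5. Ring order: lower ring C first (step 6); the upper ring C is brought in preformed (chromone to (2S)-flavanone by asymmetric conjugate addition); the two units are joined at the end.

Key step: step 6

Assumption: (R)-t-BuPyOx in step 11 is taken to be the antipode that leads to the (2S) flavanone; should a first run show the opposite sense, the mirror-image ligand would be used and nothing else changes. In step 8, whichever catalyst antipode leads to the (2R,3R) alcohol in a first run is meant.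

**Route**

Step 1
Reactants: 1 1-bromo-3,5-bis(benzyloxy)benzene
Product: 2 2-bromo-4,6-bis(benzyloxy)benzaldehyde
Conditions: POCl3, DMF, 0 → 70 °C; then H2O
Reagents that add atoms: N,N-dimethylformamide (CN(C)C=O); water (O)
Why: Vilsmeier–Haack formylation should go to the ring position para to one benzyloxy group and ortho to the other (next to bromine), as known for the dimethoxy analogue, which places the future C4 on the carbon beside the bromine that marks C8a.

Step 2
Reactants: 2 2-bromo-4,6-bis(benzyloxy)benzaldehyde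
Product: 3 [2-bromo-4,6-bis(benzyloxy)phenyl]methanol
Conditions: NaBH4, THF/MeOH, 0 °C
Reagents that add atoms: none
Why: Borohydride reduction of the aryl aldehyde, to which the aryl bromide and the benzyl ethers are inert.

Step 3
Reactants: 3 [2-bromo-4,6-bis(benzyloxy)phenyl]methanol
Product: 4 2-bromo-4,6-bis(benzyloxy)benzyl bromide
Conditions: CBr4, PPh3, CH2Cl2, 0 °C; used without storage
Reagents that add atoms: tetrabromomethane (BrC(Br)(Br)Br)
Why: Appel bromination under neutral conditions should avoid the acid-promoted self-alkylation to which this electron-rich benzylic bromide is prone.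

Step 4
Reactants: 5 2-bromo-1-[4-(benzyloxy)phenyl]ethan-1-one
Product: 6 1-[4-(benzyloxy)phenyl]-2-hydroxyethan-1-one
Conditions: HCO2Na, EtOH/H2O, reflux
Reagents that add atoms: sodium formate ([Na+].[O-]C=O)
Why: SN2 displacement of the α-bromide by formate and solvolysis of the formate ester in the same flask should give the α-hydroxy ketone without the Favorskii-type side reactions of alkoxide bases.

Step 5
Reactants: 6 1-[4-(benzyloxy)phenyl]-2-hydroxyethan-1-one
Product: 7 1-[4-(benzyloxy)phenyl]-2-(methoxymethoxy)ethan-1-one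
Conditions: MOMCl, i-Pr2NEt, CH2Cl2, 0 °C → rt
Reagents that add atoms: chloromethyl methyl ether (COCCl)
Why: O-alkylation of the primary hydroxyl masks the future O3 as a non-migrating, non-nucleophilic acetal, so that in step 6 only the enolate oxygen (future O1) can be arylated.

Step 6
Reactants: 7 1-[4-(benzyloxy)phenyl]-2-(methoxymethoxy)ethan-1-one; 4 2-bromo-4,6-bis(benzyloxy)benzyl bromide
Product: 9 5,7-bis(benzyloxy)-2-[4-(benzyloxy)phenyl]-3-(methoxymethoxy)-4H-chromene, via C-benzylated ketone 8 (not isolated)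
Conditions: LiN(SiMe3)2 (1.05 equiv), THF, −78 → 0 °C; then Cs2CO3 (2 equiv), CuI (10 mol %), 1,10-phenanthroline (20 mol %), DMF, 100 °C
Reagents that add atoms: none
Why: Proposed new method: the lithium enolate of 7 should be C-benzylated at its α-carbon (future C3) by the benzylic bromide of 4 in an SN2 reaction (C4–C3 bond) to give ketone 8, whose remaining α-hydrogen is then removed by Cs2CO3 so that the enolate oxygen (future O1) undergoes Ullmann-type intramolecular O-arylation at the aryl bromide carbon (C8a) through oxidative addition to monovalent copper and C–O reductive elimination. The closest known reaction type is the CuI-catalysed domino C-benzylation/O-arylation of 1,3-dicarbonyl compounds with 2-bromobenzyl bromides to 4H-chromenes, together with the CuI-catalysed intramolecular O-arylation of simple ketone enolates to benzofurans; new here is a mono-ketone that carries an α-alkoxy group. Ring C of the lower unit closes as a six-membered ring by C–O bond formation between the enolate oxygen and the aryl carbon; C-arylation would need a four-membered ring, and because O3 is blocked as its MOM ether the five-membered benzofuran mode is closed. No stereocentre is created, since C2 and C3 become the two ends of a tetrasubstituted enediol ether double bond, which defers both stereocentres to step 8. The step needs C- over O-benzylation (lithium enolate in THF with a soft benzylic bromide), mono-alkylation (one equivalent of base and of bromide, 8 being more hindered than 7) and reaction of the benzylic before the aryl bromide (no CuI present in the first stage).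

Step 7
Reactants: 9 5,7-bis(benzyloxy)-2-[4-(benzyloxy)phenyl]-3-(methoxymethoxy)-4H-chromene
Product: 10 5,7-bis(benzyloxy)-2-[4-(benzyloxy)phenyl]chroman-3-one (racemic)
Conditions: Me3SiOSO2CF3, 2,2'-bipyridyl, CH2Cl2, 0 °C; then H2O
Reagents that add atoms: none
Why: Silyl triflate/bipyridyl cleavage of the MOM acetal runs without Brønsted acid or water until the quench, so the enediol ether should not be hydrated at C2 (which would open the pyran ring), and the liberated enol tautomerises to the flavan-3-one.

Step 8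
Reactants: 10 5,7-bis(benzyloxy)-2-[4-(benzyloxy)phenyl]chroman-3-one (racemic)
Product: 11 (2R,3R)-5,7-bis(benzyloxy)-2-[4-(benzyloxy)phenyl]chroman-3-ol
Conditions: the enantiomer of RuCl(TsDPEN)(p-cymene) (2 mol %) that gives the (2R,3R) alcohol, HCO2H/Et3N (5:2), CH2Cl2, 30 °C
Reagents that add atoms: none
Why: Noyori–Ikariya asymmetric transfer hydrogenation under dynamic kinetic resolution: C2–H, flanked by the ketone, the aryl group and the aryloxy oxygen, should epimerise through the enol under the amine conditions while the catalyst reduces the (2R) ketone faster and from the face opposite to the C2 aryl group, setting C3 (R) and, through the resolution, C2 (R) with the 2,3-cis relationship, as in the known cis-selective reductions of 2-aryl cyclic ketones.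

Step 9
Reactants: 11 (2R,3R)-5,7-bis(benzyloxy)-2-[4-(benzyloxy)phenyl]chroman-3-ol
Product: 12 (2R,3R)-5,7-bis(benzyloxy)-2-[4-(benzyloxy)phenyl]-8-bromochroman-3-ol
Conditions: NBS, CH2Cl2, −78 → 0 °C
Reagents that add atoms: N-bromosuccinimide (O=C1CCC(=O)N1Br)
Why: Electrophilic aromatic bromination of 5,7-di-O-benzyl flavan-3-ols should go to C8 in preference to C6, as known for benzylated catechins, so the bromine blocks C8 and leaves C6 as the only nucleophilic position of ring A.

Step 10
Reactants: 13 7-hydroxy-4H-chromen-4-one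
Product: 14 7-(benzyloxy)-4H-chromen-4-one
Conditions: BnBr, K2CO3, DMF, rt
Reagents that add atoms: benzyl bromide (BrCc1ccccc1)
Why: Williamson benzylation of the phenol, which the chromone tolerates under carbonate base.

Step 11
Reactants: 14 7-(benzyloxy)-4H-chromen-4-one; 15 [4-(benzyloxy)phenyl]boronic acid
Product: 16 (2S)-7-(benzyloxy)-2-[4-(benzyloxy)phenyl]chroman-4-one
Conditions: Pd(OCOCF3)2 (5 mol %), (R)-t-BuPyOx (6 mol %), NH4PF6 (30 mol %), H2O (5 equiv), ClCH2CH2Cl, 60 °C
Reagents that add atoms: none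
Why: Enantioselective conjugate addition of the arylboronic acid to the chromone (Hayashi–Miyaura-type 1,4-addition with a pyridine–oxazoline ligand), in which the ligand controls the face of aryl transfer to C2 and the non-basic medium should prevent racemisation by retro-oxa-Michael opening.

Step 12
Reactants: 16 (2S)-7-(benzyloxy)-2-[4-(benzyloxy)phenyl]chroman-4-one
Product: 17 (2S,4S)-7-(benzyloxy)-2-[4-(benzyloxy)phenyl]chroman-4-ol
Conditions: NaBH4, THF/MeOH, 0 °C
Reagents that add atoms: none
Why: Axial hydride attack on the flavanone should give the 2,4-cis alcohol, whose C4 configuration is of no consequence because C4 is ionised in step 13.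

Step 13
Reactants: 17 (2S,4S)-7-(benzyloxy)-2-[4-(benzyloxy)phenyl]chroman-4-ol; 12 (2R,3R)-5,7-bis(benzyloxy)-2-[4-(benzyloxy)phenyl]-8-bromochroman-3-ol
Product: 18 (2R,3R)-5,7-bis(benzyloxy)-6-[(2S,4R)-7-(benzyloxy)-2-(4-(benzyloxy)phenyl)chroman-4-yl]-2-[4-(benzyloxy)phenyl]-8-bromochroman-3-ol
Conditions: BF3·OEt2 (20 mol %), 4 Å molecular sieves, CH2Cl2, −40 → 0 °C; 12 in 1.5-fold excess, the surplus to be recovered
Reagents that add atoms: none
Why: Lewis acid-promoted Friedel–Crafts alkylation (proanthocyanidin-type interflavan coupling), in which the C4 benzylic cation, stabilised by the para 7-benzyloxy group, is captured by C6 of 12 (the only free position of its ring A) and the arene should enter anti to the pseudo-equatorial C2 aryl group to favour the 2,4-trans (4R) isomer, any 2,4-cis isomer to be removed by chromatography.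

Step 14
Reactants: 18 (2R,3R)-5,7-bis(benzyloxy)-6-[(2S,4R)-7-(benzyloxy)-2-(4-(benzyloxy)phenyl)chroman-4-yl]-2-[4-(benzyloxy)phenyl]-8-bromochroman-3-ol
Product: 19 (2R,3R)-6-[(2S,4R)-7-hydroxy-2-(4-hydroxyphenyl)chroman-4-yl]-2-(4-hydroxyphenyl)chromane-3,5,7-triol (CNP0167324.2)
Conditions: H2 (1 atm), Pd(OH)2/C, Et3N, THF/MeOH, rt
Reagents that add atoms: none
Why: Hydrogenolysis should remove the five benzyl ethers and the aryl C–Br bond (the amine takes up HBr) while leaving the interflavan bond and all four stereocentres untouched.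

**Compound list**
1 | 1-bromo-3,5-bis(benzyloxy)benzene | Brc1cc(OCc2ccccc2)cc(OCc2ccccc2)c1 | starting material
2 | 2-bromo-4,6-bis(benzyloxy)benzaldehyde | O=Cc1c(Br)cc(OCc2ccccc2)cc1OCc1ccccc1 | intermediate
3 | [2-bromo-4,6-bis(benzyloxy)phenyl]methanol | OCc1c(Br)cc(OCc2ccccc2)cc1OCc1ccccc1 | intermediate
4 | 2-bromo-4,6-bis(benzyloxy)benzyl bromide | BrCc1c(Br)cc(OCc2ccccc2)cc1OCc1ccccc1 | intermediate
5 | 2-bromo-1-[4-(benzyloxy)phenyl]ethan-1-one | O=C(CBr)c1ccc(OCc2ccccc2)cc1 | starting material
6 | 1-[4-(benzyloxy)phenyl]-2-hydroxyethan-1-one | O=C(CO)c1ccc(OCc2ccccc2)cc1 | intermediate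
7 | 1-[4-(benzyloxy)phenyl]-2-(methoxymethoxy)ethan-1-one | COCOCC(=O)c1ccc(OCc2ccccc2)cc1 | intermediate
8 | 3-[2-bromo-4,6-bis(benzyloxy)phenyl]-1-[4-(benzyloxy)phenyl]-2-(methoxymethoxy)propan-1-one (racemic; C-benzylated ketone) | COCOC(Cc1c(Br)cc(OCc2ccccc2)cc1OCc1ccccc1)C(=O)c1ccc(OCc2ccccc2)cc1 | intermediate
9 | 5,7-bis(benzyloxy)-2-[4-(benzyloxy)phenyl]-3-(methoxymethoxy)-4H-chromene | COCOC1=C(c2ccc(OCc3ccccc3)cc2)Oc2cc(OCc3ccccc3)cc(OCc3ccccc3)c2C1 | intermediate
10 | 5,7-bis(benzyloxy)-2-[4-(benzyloxy)phenyl]chroman-3-one (racemic) | O=C1Cc2c(OCc3ccccc3)cc(OCc3ccccc3)cc2OC1c1ccc(OCc2ccccc2)cc1 | intermediate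
11 | (2R,3R)-5,7-bis(benzyloxy)-2-[4-(benzyloxy)phenyl]chroman-3-ol | O[C@@H]1Cc2c(OCc3ccccc3)cc(OCc3ccccc3)cc2O[C@@H]1c1ccc(OCc2ccccc2)cc1 | intermediate
12 | (2R,3R)-5,7-bis(benzyloxy)-2-[4-(benzyloxy)phenyl]-8-bromochroman-3-ol | O[C@@H]1Cc2c(OCc3ccccc3)cc(OCc3ccccc3)c(Br)c2O[C@@H]1c1ccc(OCc2ccccc2)cc1 | intermediate
13 | 7-hydroxy-4H-chromen-4-one | O=c1ccoc2cc(O)ccc12 | starting material
14 | 7-(benzyloxy)-4H-chromen-4-one | O=c1ccoc2cc(OCc3ccccc3)ccc12 | intermediate
15 | [4-(benzyloxy)phenyl]boronic acid | OB(O)c1ccc(OCc2ccccc2)cc1 | starting material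
16 | (2S)-7-(benzyloxy)-2-[4-(benzyloxy)phenyl]chroman-4-one | O=C1C[C@@H](c2ccc(OCc3ccccc3)cc2)Oc2cc(OCc3ccccc3)ccc12 | intermediate
17 | (2S,4S)-7-(benzyloxy)-2-[4-(benzyloxy)phenyl]chroman-4-ol | O[C@H]1C[C@@H](c2ccc(OCc3ccccc3)cc2)Oc2cc(OCc3ccccc3)ccc12 | intermediate
18 | (2R,3R)-5,7-bis(benzyloxy)-6-[(2S,4R)-7-(benzyloxy)-2-(4-(benzyloxy)phenyl)chroman-4-yl]-2-[4-(benzyloxy)phenyl]-8-bromochroman-3-ol | C(c5ccccc5)Oc1ccc([C@@H]2C[C@@H](c3c(OCc5ccccc5)c(Br)c4c(c3OCc3ccccc3)C[C@@H](O)[C@@H](c3ccc(OCc5ccccc5)cc3)O4)c3ccc(OCc4ccccc4)cc3O2)cc1 | intermediate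
19 | (2R,3R)-6-[(2S,4R)-7-hydroxy-2-(4-hydroxyphenyl)chroman-4-yl]-2-(4-hydroxyphenyl)chromane-3,5,7-triol | Oc1ccc([C@@H]2C[C@@H](c3c(O)cc4c(c3O)C[C@@H](O)[C@@H](c3ccc(O)cc3)O4)c3ccc(O)cc3O2)cc1 | target

**Totals**
Total steps: 14
Longest linear sequence: 9 steps (steps 1, 2, 3, 6, 7, 8, 9, 13, 14)

**Steps most likely to fail**

1. Step 6 (Proposed new method). The O-arylation of the hindered, tetrasubstituted enolate may be slower than protodebromination of the aryl–copper species or than over-alkylation and aldol chemistry of the enolate, so that the domino stalls at 8. Fallback with known chemistry, setting out from 7 and 4 and coming back at 10: the lithium enolate of 7 is alkylated with 4 and ketone 8 is isolated. Reduction of 8 with NaBH4 gives 3-[2-bromo-4,6-bis(benzyloxy)phenyl]-1-[4-(benzyloxy)phenyl]-2-(methoxymethoxy)propan-1-ol F1 as a mixture of diastereomers. The pyran ring is then closed by intramolecular etherification of the secondary alcohol onto the aryl bromide (Pd(OAc)2, 2-(di-tert-butylphosphino)-1,1'-binaphthyl, Cs2CO3, toluene, 80 °C), which should give 5,7-bis(benzyloxy)-2-[4-(benzyloxy)phenyl]-3-(methoxymethoxy)chromane F2. The MOM group is removed (HCl, MeOH/THF) to 5,7-bis(benzyloxy)-2-[4-(benzyloxy)phenyl]chroman-3-ol F3 (mixture of stereoisomers), and Dess–Martin oxidation returns ketone 10, where the stereochemistry is erased and set anew in step 8.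

2. Step 8. Epimerisation at C2 may be slow relative to reduction (a plain kinetic resolution would result), or the catalyst may discriminate the faces of this non-aryl ketone poorly. Fallback, setting out from 10 and coming back at 11: reduction of 10 with LiBH(s-Bu)3 (THF, −78 °C), which is known to give 2,3-cis flavan-3-ols, should give the racemic 2,3-cis alcohol rac-(2R,3R)-5,7-bis(benzyloxy)-2-[4-(benzyloxy)phenyl]chroman-3-ol F4. Esterification with (S)-2-methoxy-2-phenylacetic acid (DCC, DMAP) and separation of the diastereomeric esters gives (2R,3R)-5,7-bis(benzyloxy)-2-[4-(benzyloxy)phenyl]chroman-3-yl (S)-2-methoxy-2-phenylacetate F5, which is saponified (K2CO3, MeOH/THF) to 11. The other diastereomer can be recycled by saponification and Dess–Martin oxidation to 10.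

3. Step 13. Facial selectivity in the capture of the C4 cation may be poor, and the cation may alkylate ring A of its own unit, which leads to oligomers. Fallback, setting out from 12 and 17 and coming back at 18; it replaces cation capture by a stereoretentive cross-coupling. Compound 12 is iodinated at C6, its only free position in ring A (N-iodosuccinimide, CH2Cl2), to (2R,3R)-5,7-bis(benzyloxy)-2-[4-(benzyloxy)phenyl]-8-bromo-6-iodochroman-3-ol F6. Compound 17 is dehydrated (TsOH cat., toluene) to (2S)-7-(benzyloxy)-2-[4-(benzyloxy)phenyl]-2H-chromene F7, which is hydroborated with pinacolborane ([Rh(cod)2]BF4, 1,4-bis(diphenylphosphino)butane, THF). This should place boron on the benzylic carbon C4, anti to the C2 aryl group, and give 2-[(2S,4R)-7-(benzyloxy)-2-(4-(benzyloxy)phenyl)chroman-4-yl]-4,4,5,5-tetramethyl-1,3,2-dioxaborolane F8. Suzuki–Miyaura coupling of F8 with the aryl iodide of F6 under the retentive conditions for secondary benzylic boronic esters (Pd2(dba)3, PPh3, Ag2O, THF, 70 °C) should give 18, the C8 bromide being left for step 14.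

**Further compounds**
F1 | step 6 | 3-[2-bromo-4,6-bis(benzyloxy)phenyl]-1-[4-(benzyloxy)phenyl]-2-(methoxymethoxy)propan-1-ol (mixture of diastereomers) | COCOC(Cc1c(Br)cc(OCc2ccccc2)cc1OCc1ccccc1)C(O)c1ccc(OCc2ccccc2)cc1
F2 | step 6 | 5,7-bis(benzyloxy)-2-[4-(benzyloxy)phenyl]-3-(methoxymethoxy)chromane (mixture of stereoisomers) | COCOC1Cc2c(OCc3ccccc3)cc(OCc3ccccc3)cc2OC1c1ccc(OCc2ccccc2)cc1
F3 | step 6 | 5,7-bis(benzyloxy)-2-[4-(benzyloxy)phenyl]chroman-3-ol (mixture of stereoisomers) | OC1Cc2c(OCc3ccccc3)cc(OCc3ccccc3)cc2OC1c1ccc(OCc2ccccc2)cc1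
F4 | step 8 | rac-(2R,3R)-5,7-bis(benzyloxy)-2-[4-(benzyloxy)phenyl]chroman-3-ol (racemic 2,3-cis alcohol, both enantiomers written) | O[C@@H]1Cc2c(OCc3ccccc3)cc(OCc3ccccc3)cc2O[C@@H]1c1ccc(OCc2ccccc2)cc1.O[C@H]1Cc2c(OCc3ccccc3)cc(OCc3ccccc3)cc2O[C@H]1c1ccc(OCc2ccccc2)cc1
F5 | step 8 | (2R,3R)-5,7-bis(benzyloxy)-2-[4-(benzyloxy)phenyl]chroman-3-yl (S)-2-methoxy-2-phenylacetate | CO[C@H](C(=O)O[C@@H]1Cc2c(OCc3ccccc3)cc(OCc3ccccc3)cc2O[C@@H]1c1ccc(OCc2ccccc2)cc1)c1ccccc1
F6 | step 13 | (2R,3R)-5,7-bis(benzyloxy)-2-[4-(benzyloxy)phenyl]-8-bromo-6-iodochroman-3-ol | O[C@@H]1Cc2c(OCc3ccccc3)c(I)c(OCc3ccccc3)c(Br)c2O[C@@H]1c1ccc(OCc2ccccc2)cc1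
F7 | step 13 | (2S)-7-(benzyloxy)-2-[4-(benzyloxy)phenyl]-2H-chromene | C1=C[C@@H](c2ccc(OCc3ccccc3)cc2)Oc2cc(OCc3ccccc3)ccc12
F8 | step 13 | 2-[(2S,4R)-7-(benzyloxy)-2-(4-(benzyloxy)phenyl)chroman-4-yl]-4,4,5,5-tetramethyl-1,3,2-dioxaborolane | CC1(C)OB(OC1(C)C)[C@@H]1C[C@@H](c2ccc(OCc3ccccc3)cc2)Oc2cc(OCc3ccccc3)ccc12
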